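## Analysis of the target

Target 17 is a flavan: a benzene ring (ring A) fused to a saturated pyran (ring C), with a second arene (ring B) on C2. Going round ring A from the ring oxygen O1 at C8a, C8 carries a prenyl group, C7 a free hydroxyl, C6 hydrogen, C5 a methoxy group, and C4a the C4 methylene. Ring B is a 3-hydroxy-5-methoxyphenyl group. The only stereocentre is C2, of R configuration (O1 > ring B > C3 > H). It is benzylic and bonded to oxygen, and there is no second centre to relay from, so it must be set by a reagent or catalyst and then kept away from ionising conditions. The sensitive groups are the trisubstituted prenyl alkene flanked by two oxygens (acid-induced cyclisation, electrophiles, heterogeneous hydrogenation), two free phenols on electron-rich rings (oxidation), and the benzylic C2–O1 bond (acid, hydrogenolysis). The difficulty lies in differentiation: each ring holds one hydroxyl and one methoxy group in a meta relationship, ring A is pentasubstituted in a fixed pattern, and C2 must be a single enantiomer. The feature the plan rests on is that C4 is bonded to C4a, the only carbon ortho to O1 that is unsubstituted in a ring A building block, because C8 holds the prenyl group. C4a is also ortho to the C5 methoxy group and para to the C7 oxygen, so it is the most nucleophilic ring carbon, and an alkyne-terminated three-carbon chain on O1 can be closed onto it to form ring C.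

## Retrosynthetic reasoning

**17 to 16 (O–Si bonds).** Both phenols are kept as triisopropylsilyl ethers to the end. Fluoride cleavage touches neither the prenyl alkene nor the benzylic ether, so the last step carries no selectivity problem, and the two electron-rich phenols are never exposed to the metal or redox steps.

**16 to 15 (C3–C4 saturation).** The flavan 16 is traced to the 2H-chromene 15. The C3=C4 alkene is the residue of an alkyne used for ring closure. The forward step must add H2 to a cis-disubstituted alkene, spare the trisubstituted prenyl alkene, and not cleave the benzylic C2–O1 bond. A metal-free concerted hydrogen transfer meets these demands.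

**15 to 14 (C4–C4a, the key cut).** Cutting C4–C4a opens ring C to the aryl propargyl ether 14. This cut is preferred because it uses the C4a–H bond directly, so ring A needs no halogen or other handle. It also places C2 in a simple secondary propargylic position, where it is easy to set. The skeleton divides into two arenes that are bought with their oxygens in place. The forward reaction is a π-acid-catalysed 6-endo-dig attack of C4a on the terminal alkyne carbon, which must proceed without ionising the C2–O bond.

**14 to 7 + 13 (O1–C2).** The ether is cut at O1–C2 into phenol 7 and the (S)-propargylic alcohol 13, to be joined by a Mitsunobu reaction with inversion. A copper-catalysed enantioselective substitution on a racemic propargylic ester would be shorter on paper. It is not used as the main path because 7 is a 3,5-dioxygenated phenol, whose ring carbons compete with oxygen for the cationic propargyl/allenylidene-type electrophile of that chemistry. The Mitsunobu reaction is O-selective, and the meta-oxygenated ring B gives little help to ionisation at C2.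

**13 to 12 to 9 + 10; 9 to 8 (C2–C3 and the stereocentre).** Alcohol 13 comes from its C-silylated form 12 by mild methanolysis. Compound 12 comes from a catalytic enantioselective addition of the alkynylzinc 11 (made in the flask from alkyne 10) to aldehyde 9. This is where C2 is set, on a small fragment whose enantiomeric purity can be checked before coupling. Aldehyde 9 is the silyl ether of commercial 8.

**7 to 6 to 5 to 2 + 3; 2 to 1 (ring A pattern).** Phenol 7 is the monosilyl ether of the symmetric diol 6. Because the two hydroxyls of 6 are equivalent, only one monoether exists. Diol 6 comes from the bis-acetal 5, which is made by alkylating aryllithium 4 with prenyl bromide 3. Aryllithium 4 is generated by directed metalation of 2 at the carbon between the two acetal oxygens, and this step places the prenyl group at the future C8. Compound 2 is the bis-acetal of commercial 1.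

## Alternatives that were turned down

**Alternative 1:** Ring B is built rather than bought. The bonds C1'–C6' and C4'–C5' are cut, leading to the enone A1, which already holds rings A and C and the C2 stereocentre, and to dimethyl malonate A2.
- Forward key step: alkoxide-catalysed Michael addition of A2 to the β-carbon of A1, then Claisen condensation of the methyl ketone enolate onto an ester, would close the cyclohexane-1,3-dione A3. Decarboxylation, dehydrogenation and mono-O-methylation would then convert that ring into ring B.
- For it: the 1,3-relationship of the ring B oxygens falls out of the dione, and the reagents are cheap. C2 is never a benzylic propargylic ether carbon facing a Lewis acid, so on that point it is safer than the chosen route.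
- Against it: C2 of A1 is the oxygen-bearing γ-carbon of an enone, and under the basic annulation conditions γ-deprotonation can epimerise it. Aromatising A3 needs an oxidant in the presence of the prenyl alkene and the benzylic C4 of an electron-rich ring. The final mono-methylation is statistical. A1 itself needs an enantioselective chroman synthesis plus a chain extension.
- Comparison: it spends roughly six steps after A1 to make a ring that the chosen route buys as 8 with its oxygens already differentiated. The chosen route pays for this with the need to carry C2 through one gold-catalysed step.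

**Alternative 2:** Ring A is assembled by a Danheiser benzannulation, cutting C8–C8a, C6–C7 and C4a–C8a. The partners are the 4-substituted 3-methoxycyclobutenone A4, which carries the ring B carbinol chain, and the prenyl-substituted siloxyalkyne A5.
- Forward key step: heating opens A4 to a vinylketene, which adds to A5 in a (2+2) cycloaddition. 4π opening and 6π closure then give phenol A6, with the C8a hydroxyl free and the C7 oxygen silylated. Ring C would then be closed at O1–C2 by displacement of the unmasked carbinol with inversion.
- For it: the full substitution pattern of ring A and the differentiation of the C8a and C7 oxygens are dictated by the connectivity of A4 and A5. Here it is stronger than the chosen route, which relies on a directed metalation (step 2) and a statistical monosilylation (step 4).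
- Against it: A4 needs C4-alkylation of a sensitive cyclobutenone with a chiral electrophile, and A5 is a moisture-sensitive ynol silyl ether with its own multistep preparation. The cascade runs hot in the presence of a triethylsilyl ether and an alkene. After it, C2 still has to survive an inversion step.
- Comparison: the count is clearly higher than eleven. The chosen route makes ring A from commercial 1 in four simple steps and keeps the risk in one catalytic ring closure.

**Alternative 3:** Ring C is cut at C3–C4 and O1–C2, leading to the ring A salicyl alcohol A7 and the ring B styrene A8.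
- Forward key step: a confined chiral Brønsted acid dehydrates A7 to the ortho-quinone methide A9, which adds A8 in a (4+2) cycloaddition. This gives the flavan A10, identical with 16.
- For it: this is the most convergent plan. One step forms two bonds, ring C and the stereocentre, and it arrives at the saturated flavan, so no chromene has to be reduced next to the prenyl group. On step economy it is as strong as or stronger than the chosen route.
- Against it: A8 has its oxygens meta to the vinyl group, so it is an unactivated styrene without a hydrogen-bonding handle. A9 is stabilised by two oxygen donors and is therefore a weak electrophile that needs a strong acid. That acid sits next to an ortho-prenyl phenol, which cyclises to a dimethylchroman under such conditions, and next to aryl silyl ethers. Self-condensation of A9 with A7 and a racemic background reaction are likely. Enantioselectivity would be created and risked in the same step, with no chance of correction.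
- Comparison: the chosen route sets C2 in a well-behaved aldehyde addition, allows its purity to be checked at 13, and asks the key step only to preserve it. It accepts three more steps for that.

Key step: step 9

## Route

Assumption on the chemistry: the sense of induction in step 6 depends on the ligand antipode. The ligand is written as (S,S). Whichever antipode delivers 12 (checked by chiral HPLC at 13) is the one to use, and both are commercially available.

Step 1
Reactants: 1 5-methoxyresorcinol
Product: 2 1-methoxy-3,5-bis(methoxymethoxy)benzene
Conditions: NaH, MOMCl, DMF, 0 °C → rt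
Reagents that add atoms: chloromethyl methyl ether, COCCl
Why: Williamson-type O-alkylation of both phenoxides; the methoxymethyl ethers protect the phenols and serve as the directing groups for step 2.

Step 2
Reactants: 2 1-methoxy-3,5-bis(methoxymethoxy)benzene; 3 prenyl bromide (1-bromo-3-methylbut-2-ene)
Product: 5 5-methoxy-1,3-bis(methoxymethoxy)-2-(3-methylbut-2-en-1-yl)benzene, via aryllithium 4 (not isolated)
Conditions: n-BuLi, THF, 0 °C; then 3, CuI (10 mol%), −78 °C → rt
Reagents that add atoms: none
Why: Directed ortho-metalation; the carbon between the two acetal oxygens is chelated from both sides and is lithiated in preference to the carbons next to the methoxy group, and the aryl metal then displaces the primary allylic bromide (SN2).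

Step 3
Reactants: 5 5-methoxy-1,3-bis(methoxymethoxy)-2-(3-methylbut-2-en-1-yl)benzene
Product: 6 5-methoxy-2-(3-methylbut-2-en-1-yl)benzene-1,3-diol
Conditions: HCl (2 M aq.), MeOH, 40 °C, stopped at full conversion
Reagents that add atoms: none
Why: Acid-catalysed acetal methanolysis; dilute acid at mild temperature cleaves aryl methoxymethyl ethers faster than it protonates the trisubstituted alkene, so cyclisation of the ortho-prenyl phenol to a dimethylchroman should be avoided.

Step 4
Reactants: 6 5-methoxy-2-(3-methylbut-2-en-1-yl)benzene-1,3-diol
Product: 7 5-methoxy-2-(3-methylbut-2-en-1-yl)-3-(triisopropylsilyloxy)phenol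
Conditions: TIPSCl (1.0 equiv), imidazole, DMF, 0 °C; unreacted 6 and bis-silyl ether (after Bu4NF) recycled
Reagents that add atoms: triisopropylsilyl chloride, CC(C)[Si](Cl)(C(C)C)C(C)C
Why: Statistical monosilylation of a diol whose hydroxyls are equivalent by symmetry, so only one monoether can form; limiting the chloride and recycling handle over-silylation.

Step 5
Reactants: 8 3-hydroxy-5-methoxybenzaldehyde
Product: 9 3-methoxy-5-(triisopropylsilyloxy)benzaldehyde
Conditions: TIPSCl, imidazole, DMF, rt
Reagents that add atoms: triisopropylsilyl chloride, CC(C)[Si](Cl)(C(C)C)C(C)C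
Why: Standard silylation of a phenol; the hindered silyl ether withstands the organozinc, carbonate, Mitsunobu and gold steps that follow.

Step 6
Reactants: 9 3-methoxy-5-(triisopropylsilyloxy)benzaldehyde; 10 trimethylsilylacetylene
Product: 12 (1R)-1-[3-methoxy-5-(triisopropylsilyloxy)phenyl]-3-(trimethylsilyl)prop-2-yn-1-ol, via alkynylzinc 11 (not isolated)
Conditions: (S,S)-ProPhenol (10 mol%), Me2Zn (3 equiv), Ph3P=O (20 mol%), toluene, 0 °C
Reagents that add atoms: none
Why: Catalytic enantioselective alkynylation of an aryl aldehyde; the dinuclear zinc–ProPhenol complex holds aldehyde and alkynyl group on neighbouring zinc atoms and delivers the alkynyl group to one enantiotopic face, which sets the future C2 (the descriptor is R here only because the silylalkynyl group outranks the aryl group).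

Step 7
Reactants: 12 (1R)-1-[3-methoxy-5-(triisopropylsilyloxy)phenyl]-3-(trimethylsilyl)prop-2-yn-1-ol
Product: 13 (1S)-1-[3-methoxy-5-(triisopropylsilyloxy)phenyl]prop-2-yn-1-ol
Conditions: K2CO3 (0.2 equiv), MeOH, 0 °C
Reagents that add atoms: none
Why: Base-catalysed methanolysis of the C(sp)–Si bond, which is far faster than attack on the hindered aryl triisopropylsilyl ether; the carbinol centre is not touched (same spatial arrangement, descriptor now S).

Step 8
Reactants: 7 5-methoxy-2-(3-methylbut-2-en-1-yl)-3-(triisopropylsilyloxy)phenol; 13 (1S)-1-[3-methoxy-5-(triisopropylsilyloxy)phenyl]prop-2-yn-1-ol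
Product: 14 (1R)-1-[3-methoxy-5-(triisopropylsilyloxy)phenyl]prop-2-yn-1-yl 5-methoxy-2-(3-methylbut-2-en-1-yl)-3-(triisopropylsilyloxy)phenyl ether
Conditions: PPh3, DIAD, toluene, 0 °C → rt
Reagents that add atoms: none
Why: Mitsunobu etherification; the phenoxide displaces the alkoxyphosphonium group in an SN2 step with inversion, turning (S)-13 into (R)-14. The meta-oxygenated ring B gives little stabilisation to a cation at this carbon, which disfavours an ionising path.

Step 9
Reactants: 14 (1R)-1-[3-methoxy-5-(triisopropylsilyloxy)phenyl]prop-2-yn-1-yl 5-methoxy-2-(3-methylbut-2-en-1-yl)-3-(triisopropylsilyloxy)phenyl ether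
Product: 15 (2R)-5-methoxy-2-[3-methoxy-5-(triisopropylsilyloxy)phenyl]-8-(3-methylbut-2-en-1-yl)-7-(triisopropylsilyloxy)-2H-chromene
Conditions: Ph3PAuNTf2 (3 mol%), CH2Cl2, 0 °C → rt, light excluded
Reagents that add atoms: none
Why: The cationic monovalent gold centre binds the terminal alkyne, and C4a attacks the terminal alkyne carbon anti to gold in a Friedel–Crafts manner; rearomatisation and protodeauration of the vinylgold species release 15 and the catalyst. The closest known reaction type is the gold- or platinum-catalysed intramolecular hydroarylation of aryl propargyl ethers to 2H-chromenes. Ring C closes in the 6-endo-dig mode, because the short O–C–C tether puts the terminal carbon, not the internal one, within reach of C4a. No stereocentre is formed, and C2 is carried through because none of its bonds is broken. Site selectivity is secured by the substrate: C8 bears the prenyl group, so C4a is the only ortho carbon that can react, and it is activated by the ortho methoxy group and the para silyloxy group. Gold activates the alkyne in preference to the remote trisubstituted alkene, whose participation would require a medium ring. Retention at C2 requires that the benzylic propargylic ether does not ionise; the meta-placed oxygens of ring B, the poor aryloxide leaving group, the non-acidic triflimide counter-ion and the low temperature all work against ionisation. Light is excluded because 2H-chromenes open reversibly to ortho-quinone methides on irradiation, which would erase C2.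

Step 10
Reactants: 15 (2R)-5-methoxy-2-[3-methoxy-5-(triisopropylsilyloxy)phenyl]-8-(3-methylbut-2-en-1-yl)-7-(triisopropylsilyloxy)-2H-chromene
Product: 16 (2R)-5-methoxy-2-[3-methoxy-5-(triisopropylsilyloxy)phenyl]-8-(3-methylbut-2-en-1-yl)-7-(triisopropylsilyloxy)-3,4-dihydro-2H-chromene
Conditions: 2-nitrobenzenesulfonyl hydrazide (3 equiv, in portions), Et3N, CH2Cl2, rt, light excluded
Reagents that add atoms: none
Why: Diimide reduction by concerted syn transfer of H2; the rate falls steeply with alkene substitution, so the cis-disubstituted C3=C4 bond should react well before the trisubstituted prenyl alkene, and without a metal there is no hydrogenolysis of the benzylic C2–O1 bond.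

Step 11
Reactants: 16 (2R)-5-methoxy-2-[3-methoxy-5-(triisopropylsilyloxy)phenyl]-8-(3-methylbut-2-en-1-yl)-7-(triisopropylsilyloxy)-3,4-dihydro-2H-chromene
Product: 17 (2R)-2-(3-hydroxy-5-methoxyphenyl)-5-methoxy-8-(3-methylbut-2-en-1-yl)-3,4-dihydro-2H-chromen-7-ol
Conditions: Bu4NF, AcOH, THF, 0 °C
Reagents that add atoms: none
Why: Fluoride cleaves both aryl silyl ethers; acetic acid buffers the phenoxides against air oxidation, and neither the alkene nor the benzylic ether reacts.

## Compound list

1 | 5-methoxyresorcinol (5-methoxybenzene-1,3-diol) | COc1cc(O)cc(O)c1 | starting material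
2 | 1-methoxy-3,5-bis(methoxymethoxy)benzene | COCOc1cc(OC)cc(OCOC)c1 | intermediate
3 | prenyl bromide (1-bromo-3-methylbut-2-ene) | CC(C)=CCBr | starting material
4 | [4-methoxy-2,6-bis(methoxymethoxy)phenyl]lithium | [Li]c1c(OCOC)cc(OC)cc1OCOC | intermediate
5 | 5-methoxy-1,3-bis(methoxymethoxy)-2-(3-methylbut-2-en-1-yl)benzene | COCOc1cc(OC)cc(OCOC)c1CC=C(C)C | intermediate
6 | 5-methoxy-2-(3-methylbut-2-en-1-yl)benzene-1,3-diol | COc1cc(O)c(CC=C(C)C)c(O)c1 | intermediate
7 | 5-methoxy-2-(3-methylbut-2-en-1-yl)-3-(triisopropylsilyloxy)phenol | COc1cc(O)c(CC=C(C)C)c(O[Si](C(C)C)(C(C)C)C(C)C)c1 | intermediate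
8 | 3-hydroxy-5-methoxybenzaldehyde | COc1cc(O)cc(C=O)c1 | starting material
9 | 3-methoxy-5-(triisopropylsilyloxy)benzaldehyde | COc1cc(O[Si](C(C)C)(C(C)C)C(C)C)cc(C=O)c1 | intermediate
10 | trimethylsilylacetylene | C#C[Si](C)(C)C | starting material
11 | methyl[(trimethylsilyl)ethynyl]zinc | C[Zn]C#C[Si](C)(C)C | intermediate
12 | (1R)-1-[3-methoxy-5-(triisopropylsilyloxy)phenyl]-3-(trimethylsilyl)prop-2-yn-1-ol | COc1cc(O[Si](C(C)C)(C(C)C)C(C)C)cc([C@H](C#C[Si](C)(C)C)O)c1 | intermediate
13 | (1S)-1-[3-methoxy-5-(triisopropylsilyloxy)phenyl]prop-2-yn-1-ol | COc1cc(O[Si](C(C)C)(C(C)C)C(C)C)cc([C@H](C#C)O)c1 | intermediate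
14 | (1R)-1-[3-methoxy-5-(triisopropylsilyloxy)phenyl]prop-2-yn-1-yl 5-methoxy-2-(3-methylbut-2-en-1-yl)-3-(triisopropylsilyloxy)phenyl ether | COc1cc(O[Si](C(C)C)(C(C)C)C(C)C)cc([C@@H](C#C)Oc2cc(OC)cc(O[Si](C(C)C)(C(C)C)C(C)C)c2CC=C(C)C)c1 | intermediate
15 | (2R)-5-methoxy-2-[3-methoxy-5-(triisopropylsilyloxy)phenyl]-8-(3-methylbut-2-en-1-yl)-7-(triisopropylsilyloxy)-2H-chromene | COc1cc(O[Si](C(C)C)(C(C)C)C(C)C)cc([C@H]2C=Cc3c(OC)cc(O[Si](C(C)C)(C(C)C)C(C)C)c(CC=C(C)C)c3O2)c1 | intermediate
16 | (2R)-5-methoxy-2-[3-methoxy-5-(triisopropylsilyloxy)phenyl]-8-(3-methylbut-2-en-1-yl)-7-(triisopropylsilyloxy)-3,4-dihydro-2H-chromene | COc1cc(O[Si](C(C)C)(C(C)C)C(C)C)cc([C@H]2CCc3c(OC)cc(O[Si](C(C)C)(C(C)C)C(C)C)c(CC=C(C)C)c3O2)c1 | intermediate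
17 | (2R)-2-(3-hydroxy-5-methoxyphenyl)-5-methoxy-8-(3-methylbut-2-en-1-yl)-3,4-dihydro-2H-chromen-7-ol | COc1cc(O)cc([C@H]2CCc3c(OC)cc(O)c(CC=C(C)C)c3O2)c1 | target

## Step count and risk

Total: 11 steps. Longest linear sequence: 8 steps (steps 1–4 and 8–11, from 1); the ring B branch contributes steps 5–7.

**Step 9 (key step).** The most likely failure is erosion of the C2 configuration, either by gold- or acid-promoted ionisation of the benzylic propargylic C–O bond or by a sigmatropic detour through an allenyl dienone. Acid- or light-induced ring opening of the electron-rich chromene is a further risk.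
- Fallback: close O1–C2 last and avoid both the π-acid and the chromene. It sets out from 5 and 13 and returns to the route at 17.
- Compound 5 is lithiated between the acetal and methoxy oxygens (n-BuLi, THF) and iodinated to 2-iodo-1-methoxy-3,5-bis(methoxymethoxy)-4-(3-methylbut-2-en-1-yl)benzene F1.
- Sonogashira coupling of F1 with 13 (PdCl2(PPh3)2, CuI, Et3N) gives (1R)-1-[3-methoxy-5-(triisopropylsilyloxy)phenyl]-3-[6-methoxy-2,4-bis(methoxymethoxy)-3-(3-methylbut-2-en-1-yl)phenyl]prop-2-yn-1-ol F2.
- Excess diimide saturates the alkyne to (1S)-1-[3-methoxy-5-(triisopropylsilyloxy)phenyl]-3-[6-methoxy-2,4-bis(methoxymethoxy)-3-(3-methylbut-2-en-1-yl)phenyl]propan-1-ol F3.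
- Dilute HCl in MeOH removes both acetals to give 4-{(3S)-3-hydroxy-3-[3-methoxy-5-(triisopropylsilyloxy)phenyl]propyl}-5-methoxy-2-(3-methylbut-2-en-1-yl)benzene-1,3-diol F4.
- Mitsunobu cyclisation (PPh3, DIAD) closes ring C with inversion, using the only hydroxyl ortho to the chain, to give (2R)-5-methoxy-2-[3-methoxy-5-(triisopropylsilyloxy)phenyl]-8-(3-methylbut-2-en-1-yl)-3,4-dihydro-2H-chromen-7-ol F5.
- Bu4NF then gives 17.

**Step 8.** The ortho-substituted phenol may react slowly, allowing partial ionisation of the activated alkoxyphosphonium intermediate and loss of enantiomeric purity, or side reactions with the azodicarboxylate.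
- Fallback: from 13 (its configuration then no longer matters), Boc2O and DMAP give tert-butyl (1S)-1-[3-methoxy-5-(triisopropylsilyloxy)phenyl]prop-2-yn-1-yl carbonate F6.
- A copper-catalysed enantioselective propargylic etherification of F6 with 7 ((CuOTf)2·C6H6, chiral pybox ligand, iPr2NEt) then sets C2 by the ligand through a copper allenylidene and returns to the route at 14.
- This is held in reserve because ring-carbon attack by the electron-rich phenol may compete there.

**Step 10.** The risks are over-reduction reaching the prenyl alkene, or incomplete conversion with loss of the labile chromene on long standing.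
- Fallback: replace hydrogen transfer from diimide by homogeneous catalytic hydrogenation with RhCl(PPh3)3 and H2 (1 atm) in benzene/EtOH. This catalyst discriminates strongly against trisubstituted alkenes and does not cleave benzylic ethers.
- It leads from 15 directly to 16 with no new compound (entry F0).

**Step 2.** The risks are metalation at the carbon next to the methoxy group, and inefficient alkylation by SN2′ attack, homocoupling or proton transfer.
- Fallback: quench aryllithium 4 with iodine to give 2-iodo-5-methoxy-1,3-bis(methoxymethoxy)benzene F7, from which a regioisomer can be removed by crystallisation.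
- Stille coupling of F7 with tributyl(3-methylbut-2-en-1-yl)stannane (Pd(PPh3)4, DMF, 80 °C) then installs the prenyl group and returns to the route at 5.

**Step 6.** Facial selectivity may be insufficient with this aldehyde.
- Fallback: add ethynylmagnesium bromide to 9 to give racemic 1-[3-methoxy-5-(triisopropylsilyloxy)phenyl]prop-2-yn-1-ol F8.
- Resolve F8 by lipase-catalysed acylation (Candida antarctica lipase B, vinyl acetate). By the usual empirical rule for secondary alcohols, the R enantiomer is acetylated to (1R)-1-[3-methoxy-5-(triisopropylsilyloxy)phenyl]prop-2-yn-1-yl acetate F9, and the S alcohol is left.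
- The unreacted alcohol is 13, where the route is rejoined.

## Further compounds

F1 | step 9 | 2-iodo-1-methoxy-3,5-bis(methoxymethoxy)-4-(3-methylbut-2-en-1-yl)benzene | COCOc1cc(OC)c(I)c(OCOC)c1CC=C(C)C
F2 | step 9 | (1R)-1-[3-methoxy-5-(triisopropylsilyloxy)phenyl]-3-[6-methoxy-2,4-bis(methoxymethoxy)-3-(3-methylbut-2-en-1-yl)phenyl]prop-2-yn-1-ol | COc1cc(O[Si](C(C)C)(C(C)C)C(C)C)cc([C@H](C#Cc2c(OC)cc(OCOC)c(CC=C(C)C)c2OCOC)O)c1
F3 | step 9 | (1S)-1-[3-methoxy-5-(triisopropylsilyloxy)phenyl]-3-[6-methoxy-2,4-bis(methoxymethoxy)-3-(3-methylbut-2-en-1-yl)phenyl]propan-1-ol | COc1cc(O[Si](C(C)C)(C(C)C)C(C)C)cc([C@H](CCc2c(OC)cc(OCOC)c(CC=C(C)C)c2OCOC)O)c1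
F4 | step 9 | 4-{(3S)-3-hydroxy-3-[3-methoxy-5-(triisopropylsilyloxy)phenyl]propyl}-5-methoxy-2-(3-methylbut-2-en-1-yl)benzene-1,3-diol | COc1cc(O[Si](C(C)C)(C(C)C)C(C)C)cc([C@H](CCc2c(OC)cc(O)c(CC=C(C)C)c2O)O)c1
F5 | step 9 | (2R)-5-methoxy-2-[3-methoxy-5-(triisopropylsilyloxy)phenyl]-8-(3-methylbut-2-en-1-yl)-3,4-dihydro-2H-chromen-7-ol | COc1cc(O[Si](C(C)C)(C(C)C)C(C)C)cc([C@H]2CCc3c(OC)cc(O)c(CC=C(C)C)c3O2)c1
F6 | step 8 | tert-butyl (1S)-1-[3-methoxy-5-(triisopropylsilyloxy)phenyl]prop-2-yn-1-yl carbonate | COc1cc(O[Si](C(C)C)(C(C)C)C(C)C)cc([C@H](C#C)OC(=O)OC(C)(C)C)c1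
F0 | step 10 | none | none
F7 | step 2 | 2-iodo-5-methoxy-1,3-bis(methoxymethoxy)benzene | COCOc1cc(OC)cc(OCOC)c1I
F8 | step 6 | racemic 1-[3-methoxy-5-(triisopropylsilyloxy)phenyl]prop-2-yn-1-ol | COc1cc(O[Si](C(C)C)(C(C)C)C(C)C)cc(C(O)C#C)c1
F9 | step 6 | (1R)-1-[3-methoxy-5-(triisopropylsilyloxy)phenyl]prop-2-yn-1-yl acetate | COc1cc(O[Si](C(C)C)(C(C)C)C(C)C)cc([C@@H](C#C)OC(C)=O)c1
A1 | alternative 1 | (E)-4-[(2R)-5-methoxy-8-(3-methylbut-2-en-1-yl)-7-(triisopropylsilyloxy)-3,4-dihydro-2H-chromen-2-yl]but-3-en-2-one | CC(=O)/C=C/[C@H]1CCc2c(OC)cc(O[Si](C(C)C)(C(C)C)C(C)C)c(CC=C(C)C)c2O1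
A2 | alternative 1 | dimethyl malonate | COC(=O)CC(=O)OC
A3 | alternative 1 | methyl 2-[(2R)-5-methoxy-8-(3-methylbut-2-en-1-yl)-7-(triisopropylsilyloxy)-3,4-dihydro-2H-chromen-2-yl]-4,6-dioxocyclohexane-1-carboxylate (ring centres unassigned) | COC(=O)C1C(=O)CC(=O)CC1[C@H]1CCc2c(OC)cc(O[Si](C(C)C)(C(C)C)C(C)C)c(CC=C(C)C)c2O1
A4 | alternative 2 | 3-methoxy-4-{(3S)-3-[3-methoxy-5-(triisopropylsilyloxy)phenyl]-3-(triethylsilyloxy)propyl}cyclobut-2-en-1-one (ring centre unassigned) | COC1=CC(=O)C1CC[C@H](O[Si](CC)(CC)CC)c1cc(OC)cc(O[Si](C(C)C)(C(C)C)C(C)C)c1
A5 | alternative 2 | triisopropyl[(5-methylhex-4-en-1-yn-1-yl)oxy]silane | CC(C)=CCC#CO[Si](C(C)C)(C(C)C)C(C)C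
A6 | alternative 2 | 3-methoxy-2-{(3S)-3-[3-methoxy-5-(triisopropylsilyloxy)phenyl]-3-(triethylsilyloxy)propyl}-6-(3-methylbut-2-en-1-yl)-5-(triisopropylsilyloxy)phenol | Oc1c(CC=C(C)C)c(O[Si](C(C)C)(C(C)C)C(C)C)cc(OC)c1CC[C@H](O[Si](CC)(CC)CC)c1cc(OC)cc(O[Si](C(C)C)(C(C)C)C(C)C)c1
A7 | alternative 3 | 2-(hydroxymethyl)-3-methoxy-6-(3-methylbut-2-en-1-yl)-5-(triisopropylsilyloxy)phenol | OCc1c(OC)cc(O[Si](C(C)C)(C(C)C)C(C)C)c(CC=C(C)C)c1O
A8 | alternative 3 | 1-ethenyl-3-methoxy-5-(triisopropylsilyloxy)benzene | C=Cc1cc(OC)cc(O[Si](C(C)C)(C(C)C)C(C)C)c1
A9 | alternative 3 | 5-methoxy-6-methylidene-2-(3-methylbut-2-en-1-yl)-3-(triisopropylsilyloxy)cyclohexa-2,4-dien-1-one | C=C1C(OC)=CC(O[Si](C(C)C)(C(C)C)C(C)C)=C(CC=C(C)C)C1=O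
A10 | alternative 3 | (2R)-5-methoxy-2-[3-methoxy-5-(triisopropylsilyloxy)phenyl]-8-(3-methylbut-2-en-1-yl)-7-(triisopropylsilyloxy)-3,4-dihydro-2H-chromene (identical with 16) | COc1cc(O[Si](C(C)C)(C(C)C)C(C)C)cc([C@H]2CCc3c(OC)cc(O[Si](C(C)C)(C(C)C)C(C)C)c(CC=C(C)C)c3O2)c1
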